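**Late readings.** Start from the last readings of the two earlier runs, where the readings have stopped moving within their scatter. At 8.00 min the amber run has converted 37.9% of the two substrates together, and what is left holds an excess of right-handed substrate of 20.1%.

in all of them: left-handed substrate 0.050 M; right-handed substrate 0.050 M; added ligand 0.19 mM
- amber: coupling partner 0.80 equiv; free catalyst 0.81 mol%; run made earlier
- grey: coupling partner 0.80 equiv; free catalyst 1.3 mol%; run made earlier
- flask: coupling partner 0.800 equiv; free catalyst 0.58 mol%; time 8.0 min

| run | time / min | right-handed substrate / % | left-handed substrate / % |
|---|---|---|---|
| amber | 0.667 | 42.4 | 32.6 |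
| amber | 2.00 | 38.5 | 26.4 |
| amber | 4.00 | 37.8 | 25.0 |
| amber | 6.00 | 37.5 | 25.2 |
| amber | 8.00 | 37.3 | 24.8 |
| grey | 1.50 | 38.0 | 25.3 |
| grey | 3.00 | 36.4 | 23.5 |
| grey | 5.00 | 37.0 | 23.8 |
| grey | 6.00 | 36.6 | 23.7 |
| grey | 8.00 | 36.5 | 23.5 |

(readings scatter by 0.5 percentage points)

- whether the excess of right-handed substrate over left-handed substrate among what is left of the two reaches 95% by 8.0 min (no / yes)
- the highest excess of right-handed substrate over left-handed substrate among what is left of the two up to 8.0 min

- free catalyst is single-handed; left-handed substrate and right-handed substrate are mirror images of each other, charged as a racemate, each of them at the stated concentration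
- steps under discussion: coupling partner + free catalyst + left-handed substrate -> free catalyst + left-handed product; coupling partner + free catalyst + right-handed substrate -> free catalyst + right-handed product; free catalyst -> spent catalyst; coupling partner -> decomposition product; free catalyst + added ligand <-> idle complex

**Frozen ratio.** Divide that excess by the fraction converted and call the result the gain, 0.531. The last grey reading gives 0.542, and the first amber reading, at 25.0% converted, gives 0.523, so freeze the gain over this range.

**Ceiling number.** Each conversion uses one coupling partner, the limiting reagent here, so 0.800 equiv on one substrate caps the flask's conversion at a fraction 0.400 of both. Multiply gain by cap into one number, 21.2%, the ceiling excess: the excess at this gain if conversion reaches the cap.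

**Testing it.** The number ignores catalyst, and the flask has less of it than the amber run, which stopped at 37.9%. So expect the flask to stop lower, just under the ceiling, which stands below the 95% wanted, and answer no.

**The result.** The forecast says no with a top of 18%, lower than my ceiling, and reads “a kinetic resolution that stalls early”. The flask gives no and a top of 19.7%.

    coupling partner + free catalyst + left-handed substrate → free catalyst + left-handed product (k = 1500 M⁻² s⁻¹)
    coupling partner + free catalyst + right-handed substrate → free catalyst + right-handed product (k = 620 M⁻² s⁻¹)
    free catalyst → spent catalyst (k = 0.00700 s⁻¹)
    coupling partner → decomposition product (k = 1.60 × 10⁻⁴ s⁻¹)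
    free catalyst + added ligand ⇌ idle complex, settled at all times (K = 2600 M⁻¹)

**What stands.** By 8.00 min the flask has converted 37.0% of both substrates, short of the cap, and the ceiling scaled by that share of the cap is 19.6%. The neighbour flask with 0.200 equiv has a ceiling of 5.30% and tops out at 4.25%, its gain being 0.440 at a conversion below the frozen range. In the flask, free catalyst has a half-life of 1.7 min on its own, shorter than the 2.3 min of coupling partner through the right-handed coupling alone at 0.526 min, and at that moment the left-handed coupling uses coupling partner 2.0 times as fast as the right-handed one. At 8.00 min the flask holds 6.32% of its catalyst as free catalyst and 6.07% of its coupling partner.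

The runs are simulated for an exercise, noise included.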